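**Plan**

1. Retrosynthesis: remove ten benzyl ethers and four ring-A bromine caps; take C3–OH of the epigallocatechin half back to C3–B; cut O1–C2 and C3–C4 of that half's ring C together (oxa-Diels–Alder) into a biaryl (Z)-styrenyl boronate and an o-quinone methide; boronate ← alkyne ← aldehyde; cut the biaryl bond (Suzuki–Miyaura) into a 6'-metalated epicatechin and a bromo-gallaldehyde.
2. Forward: rings A, C and B of the epicatechin half come intact from (–)-epicatechin; the pyrogallol ring is attached by cross-coupling; C2–C3 of the second half is grown as a (Z)-alkenyl boronate; the second phloroglucinol ring A arrives as an o-quinone methide and the last ring (ring C of the epigallocatechin half) closes; oxidation and hydrogenolysis finish.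
3. Enabling feature: in the epigallocatechin half, O1–C8a–C4a–C4 is the oxa-diene of a phloroglucinol o-quinone methide, and C2 is benzylic to the para-oxygenated pyrogallol ring B, so a C2=C3 styrene carrying boron at C3 is polarised to give O1–C2 and C3–C4.
4. Stereochemistry: C2/C3 of the epicatechin half come from the chiral pool; the 2,3-cis relation of the new ring comes from the Z alkene (suprafacial cycloaddition), its absolute sense from a chiral Brønsted acid, and C–B → C–O goes with retention.
5. Helpers: bromine at C6/C8 of both A rings steers iodination to ring B and silences the phloroglucinol rings toward the o-quinone methide; boron masks the C3 hydroxyl; all are removed at the end.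

Key step: step 11

Remark: the target SMILES fixes four stereocentres but not the sense of the tri-ortho-substituted biaryl axis; the route fixes (2R,3R) in both halves and carries the axis as it forms, atropisomers (if configurationally stable) being separated at the stage of 19.

**Route**

Step 1
Reactants: 1 (–)-epicatechin
Product: 2 5,7,3',4'-tetra-O-benzyl-(–)-epicatechin
Conditions: BnBr (4.4 equiv), K2CO3, DMF, rt
Reagents that add atoms: benzyl bromide BrCc1ccccc1
Why: Williamson ether synthesis in which K2CO3 deprotonates only the four phenols, so the C3 alcohol stays free and C2/C3 are not touched.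

Step 2
Reactants: 2 5,7,3',4'-tetra-O-benzyl-(–)-epicatechin
Product: 3 3,5,7,3',4'-penta-O-benzyl-(–)-epicatechin
Conditions: NaH, BnBr, Bu4NI (cat.), DMF, 0 °C → rt
Reagents that add atoms: benzyl bromide BrCc1ccccc1
Why: Williamson benzylation of the secondary alcohol through its sodium alkoxide, safe for C2 because with all phenols capped no quinone-methide ring opening is available.

Step 3
Reactants: 3 3,5,7,3',4'-penta-O-benzyl-(–)-epicatechin
Product: 5 6,8-dibromo-6'-iodo-3,5,7,3',4'-penta-O-benzyl-(–)-epicatechin, via 6,8-dibromide 4 (not isolated)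
Conditions: NBS (2.05 equiv), CH2Cl2, −20 °C → rt; then NIS (1.2 equiv), TFA (cat.), MeCN, 0 °C → rt
Reagents that add atoms: N-bromosuccinimide O=C1CCC(=O)N1Br; N-iodosuccinimide O=C1CCC(=O)N1I
Why: Electrophilic aromatic halogenation in order of ring nucleophilicity, the phloroglucinol-type ring A taking both bromines (C8, then C6), after which iodination should go to ring B at C6', para to the 3'-benzyloxy group.

Step 4
Reactants: 6 3,4,5-tris(benzyloxy)benzaldehyde
Product: 7 2-bromo-3,4,5-tris(benzyloxy)benzaldehyde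
Conditions: NBS, MeCN, rt
Reagents that add atoms: N-bromosuccinimide O=C1CCC(=O)N1Br
Why: Electrophilic aromatic bromination at the only type of free position (C2, equivalent to C6), activated ortho and para by the benzyloxy groups.

Step 5
Reactants: 5 6,8-dibromo-6'-iodo-3,5,7,3',4'-penta-O-benzyl-(–)-epicatechin; 7 2-bromo-3,4,5-tris(benzyloxy)benzaldehyde
Product: 9 biaryl aldehyde (C6' of the epicatechin unit bonded to C2 of the 3,4,5-tris(benzyloxy)benzaldehyde ring), via aryl pinacol boronate 8 (not isolated)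
Conditions: B2pin2, PdCl2(dppf) (5 mol %), KOAc, dioxane, 80 °C; then 7, aq K3PO4, 90 °C
Reagents that add atoms: none
Why: Miyaura borylation followed by Suzuki–Miyaura coupling in one pot, in which zerovalent palladium should insert into C–I much faster than into the hindered, electron-rich ring-A C–Br bonds, and the ortho-formyl group activates the bromide of 7 in the second stage.

Step 6
Reactants: 9 biaryl aldehyde
Product: 10 biaryl terminal alkyne (ethynyl in place of formyl)
Conditions: dimethyl (1-diazo-2-oxopropyl)phosphonate, K2CO3, MeOH/THF, 0 °C → rt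
Reagents that add atoms: Bestmann–Ohira reagent CC(=O)C(=[N+]=[N-])P(=O)(OC)OC
Why: Ohira–Bestmann (Seyferth–Gilbert) homologation turns the aryl aldehyde into the terminal alkyne under carbonate conditions that leave aryl bromides and benzyl ethers alone.

Step 7
Reactants: 10 biaryl terminal alkyne
Product: 11 (Z)-alkenyl pinacol boronate (aryl and Bpin cis)
Conditions: HBpin, [Rh(cod)Cl]2 (3 mol %), PiPr3 (12 mol %), Et3N, cyclohexane/THF, rt
Reagents that add atoms: pinacolborane [H]B1OC(C)(C)C(C)(C)O1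
Why: [Rh(cod)Cl]2/PiPr3-catalysed formal trans-hydroboration of a terminal alkyne through a vinylidene complex should give the (Z)-1-alkenylboronate, fixing the geometry that becomes the 2,3-cis relation.

Step 8
Reactants: 12 2,4,6-trihydroxybenzaldehyde
Product: 13 2-hydroxy-4,6-bis(benzyloxy)benzaldehyde
Conditions: BnBr (2.1 equiv), K2CO3, DMF, rt
Reagents that add atoms: benzyl bromide BrCc1ccccc1
Why: Williamson ether synthesis, selective because the remaining hydroxyl is hydrogen-bonded to the formyl group and is the least nucleophilic.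

Step 9
Reactants: 13 2-hydroxy-4,6-bis(benzyloxy)benzaldehyde
Product: 14 3,5-dibromo-2-hydroxy-4,6-bis(benzyloxy)benzaldehyde
Conditions: NBS (2.05 equiv), CH2Cl2, 0 °C → rt
Reagents that add atoms: N-bromosuccinimide O=C1CCC(=O)N1Br
Why: Electrophilic aromatic bromination fills the two remaining ring positions, both ortho/para to oxygen donors, installing the blocking bromines.

Step 10
Reactants: 14 3,5-dibromo-2-hydroxy-4,6-bis(benzyloxy)benzaldehyde
Product: 15 2,4-dibromo-3,5-bis(benzyloxy)-6-(hydroxymethyl)phenol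
Conditions: NaBH4, THF/MeOH, 0 °C
Reagents that add atoms: none
Why: Borohydride reduction of the aldehyde gives the salicyl alcohol that serves as o-quinone methide precursor.

Step 11
Reactants: 11 (Z)-alkenyl pinacol boronate; 15 2,4-dibromo-3,5-bis(benzyloxy)-6-(hydroxymethyl)phenol
Product: 17 2,3-cis-3-(pinacolatoboryl)flavan cycloadduct (new 5,7-bis(benzyloxy)-6,8-dibromochroman ring on the pyrogallol ring), via o-quinone methide 16 (not isolated)
Conditions: 15 (2.5 equiv, slow addition), 3,3'-bis(2,4,6-triisopropylphenyl)-BINOL N-triflylphosphoramide (10 mol %, the enantiomer that gives 17), 5 Å molecular sieves, toluene, −20 °C → rt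
Reagents that add atoms: none
Why: Proposed new method: the chiral acid dehydrates 15 to o-quinone methide 16, held as a hydrogen-bonded ion pair, whose C8a=O/C4a=CH2 heterodiene should undergo an inverse-electron-demand, concerted but asynchronous oxa-Diels–Alder reaction with the (Z)-styrenyl boronate, C4–C3 bond formation leading and O1–C2 closure following as positive charge builds at C2, where the para-benzyloxy group of the pyrogallol ring and σ(C–B) hyperconjugation stabilise it; the closest known reaction type is the chiral-Brønsted-acid-catalysed [4+2] cycloaddition of o-quinone methides with styrenes to 2-arylchromans, an alkenyl pinacol boronate not having been used as the 2π partner. The pyran ring is closed by [4+2] cycloaddition (O1–C2 and C3–C4 in one event; in the stepwise limit a 6-endo capture of the benzylic cation by the phenol oxygen). The 2,3-cis relation follows from suprafacial addition across the Z double bond, and the absolute sense from the alkene face left open by the chiral counter-anion, the catalyst antipode being chosen to match; because the epicatechin half is enantiopure, attack on the other face gives a separable diastereomer. Regioselectivity (oxygen to the aryl-bearing carbon) is secured by the pyrogallol ring and the β-boron effect acting in the same direction; chemoselectivity against boron-to-carbon alkenyl transfer is secured by the weakly Lewis acidic, hindered pinacol ester and the absence of base, and against Friedel–Crafts benzylation by the bromine caps on both phloroglucinol rings and the slow addition of 15.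

Step 12
Reactants: 17 2,3-cis-3-(pinacolatoboryl)flavan cycloadduct
Product: 18 protected dimer with free (2R,3R)-3-hydroxyl in the epigallocatechin half
Conditions: 30% H2O2, 2 M NaOH, THF, 0 °C → rt
Reagents that add atoms: hydrogen peroxide OO
Why: Oxidation of the secondary alkyl boronate with alkaline hydrogen peroxide proceeds by 1,2-migration of carbon from boron to oxygen with retention, turning the cis C–B bond into the cis C3–OH.

Step 13
Reactants: 18 protected dimer with free 3-hydroxyl
Product: 19 degalloyl theasinensin F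
Conditions: H2 (1 atm), Pd(OH)2/C, NaHCO3, THF/MeOH/H2O, rt; work-up under argon
Reagents that add atoms: none
Why: Catalytic hydrogenolysis over Pd(OH)2/C should cleave the ten benzyl ethers and hydrodehalogenate the four aryl bromides in one operation, with bicarbonate buffering the HBr so that the flavan-3-ol units are not epimerised.

**Compound list**

1 | (–)-epicatechin, (2R,3R)-2-(3,4-dihydroxyphenyl)chromane-3,5,7-triol | Oc1cc(O)c2c(c1)O[C@H](c1ccc(O)c(O)c1)[C@H](O)C2 | starting material
2 | 5,7,3',4'-tetra-O-benzyl-(–)-epicatechin (2R,3R; 3-OH free) | O(Cc1ccccc1)c1cc(OCc2ccccc2)c2c(c1)O[C@H](c1ccc(OCc3ccccc3)c(OCc3ccccc3)c1)[C@H](O)C2 | intermediate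
3 | 3,5,7,3',4'-penta-O-benzyl-(–)-epicatechin (2R,3R) | O(Cc1ccccc1)c1cc(OCc2ccccc2)c2c(c1)O[C@H](c1ccc(OCc3ccccc3)c(OCc3ccccc3)c1)[C@H](OCc1ccccc1)C2 | intermediate
4 | 6,8-dibromo-3,5,7,3',4'-penta-O-benzyl-(–)-epicatechin (2R,3R) | O(Cc1ccccc1)c1c(Br)c(OCc2ccccc2)c2c(c1Br)O[C@H](c1ccc(OCc3ccccc3)c(OCc3ccccc3)c1)[C@H](OCc1ccccc1)C2 | intermediate (not isolated)
5 | 6,8-dibromo-6'-iodo-3,5,7,3',4'-penta-O-benzyl-(–)-epicatechin (2R,3R; iodine on ring B para to the 3'-benzyloxy group) | O(Cc1ccccc1)c1c(Br)c(OCc2ccccc2)c2c(c1Br)O[C@H](c1cc(OCc3ccccc3)c(OCc3ccccc3)cc1I)[C@H](OCc1ccccc1)C2 | intermediate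
6 | 3,4,5-tris(benzyloxy)benzaldehyde | O=Cc1cc(OCc2ccccc2)c(OCc2ccccc2)c(OCc2ccccc2)c1 | starting material
7 | 2-bromo-3,4,5-tris(benzyloxy)benzaldehyde | O=Cc1cc(OCc2ccccc2)c(OCc2ccccc2)c(OCc2ccccc2)c1Br | intermediate
8 | 6,8-dibromo-6'-(4,4,5,5-tetramethyl-1,3,2-dioxaborolan-2-yl)-3,5,7,3',4'-penta-O-benzyl-(–)-epicatechin (2R,3R) | O(Cc1ccccc1)c1c(Br)c(OCc2ccccc2)c2c(c1Br)O[C@H](c1cc(OCc3ccccc3)c(OCc3ccccc3)cc1B4OC(C)(C)C(C)(C)O4)[C@H](OCc1ccccc1)C2 | intermediate (not isolated)
9 | biaryl aldehyde: 2-[4,5-bis(benzyloxy)-2-[(2R,3R)-3,5,7-tris(benzyloxy)-6,8-dibromochroman-2-yl]phenyl]-3,4,5-tris(benzyloxy)benzaldehyde | O(Cc1ccccc1)c1c(Br)c(OCc2ccccc2)c2c(c1Br)O[C@H](c1cc(OCc3ccccc3)c(OCc3ccccc3)cc1-c1c(C=O)cc(OCc3ccccc3)c(OCc3ccccc3)c1OCc1ccccc1)[C@H](OCc1ccccc1)C2 | intermediate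
10 | biaryl alkyne: (2R,3R)-3,5,7-tris(benzyloxy)-6,8-dibromo-2-[4,5-bis(benzyloxy)-2-(2,3,4-tris(benzyloxy)-6-ethynylphenyl)phenyl]chromane | O(Cc1ccccc1)c1c(Br)c(OCc2ccccc2)c2c(c1Br)O[C@H](c1cc(OCc3ccccc3)c(OCc3ccccc3)cc1-c1c(C#C)cc(OCc3ccccc3)c(OCc3ccccc3)c1OCc1ccccc1)[C@H](OCc1ccccc1)C2 | intermediate
11 | (Z)-alkenyl boronate: as 10 with (Z)-2-(4,4,5,5-tetramethyl-1,3,2-dioxaborolan-2-yl)ethenyl in place of ethynyl | O(Cc1ccccc1)c1c(Br)c(OCc2ccccc2)c2c(c1Br)O[C@H](c1cc(OCc3ccccc3)c(OCc3ccccc3)cc1-c1c(/C=C\B4OC(C)(C)C(C)(C)O4)cc(OCc3ccccc3)c(OCc3ccccc3)c1OCc1ccccc1)[C@H](OCc1ccccc1)C2 | intermediate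
12 | 2,4,6-trihydroxybenzaldehyde | O=Cc1c(O)cc(O)cc1O | starting material
13 | 2-hydroxy-4,6-bis(benzyloxy)benzaldehyde | O=Cc1c(O)cc(OCc2ccccc2)cc1OCc1ccccc1 | intermediate
14 | 3,5-dibromo-2-hydroxy-4,6-bis(benzyloxy)benzaldehyde | O=Cc1c(O)c(Br)c(OCc2ccccc2)c(Br)c1OCc1ccccc1 | intermediate
15 | 2,4-dibromo-3,5-bis(benzyloxy)-6-(hydroxymethyl)phenol | OCc1c(O)c(Br)c(OCc2ccccc2)c(Br)c1OCc1ccccc1 | intermediate
16 | o-quinone methide: 2,4-dibromo-3,5-bis(benzyloxy)-6-methylidenecyclohexa-2,4-dien-1-one | C=C1C(=O)C(Br)=C(OCc2ccccc2)C(Br)=C1OCc1ccccc1 | intermediate (not isolated)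
17 | cycloadduct: as 11 with the alkenyl boronate replaced by a 2,3-cis-5,7-bis(benzyloxy)-6,8-dibromo-3-(pinacolatoboryl)chroman-2-yl ring (same spatial arrangement as (2R,3R) in 18; the formal C2 descriptor changes with boron at C3) | O(Cc1ccccc1)c1c(Br)c(OCc2ccccc2)c2c(c1Br)O[C@H](c1cc(OCc3ccccc3)c(OCc3ccccc3)cc1-c1c([C@H]4Oc5c(Br)c(OCc6ccccc6)c(Br)c(OCc6ccccc6)c5C[C@H]4B6OC(C)(C)C(C)(C)O6)cc(OCc3ccccc3)c(OCc3ccccc3)c1OCc1ccccc1)[C@H](OCc1ccccc1)C2 | intermediate
18 | protected dimer: as 17 with (2R,3R)-3-hydroxyl in place of boron (deca-O-benzyl, tetrabromo) | O(Cc1ccccc1)c1c(Br)c(OCc2ccccc2)c2c(c1Br)O[C@H](c1cc(OCc3ccccc3)c(OCc3ccccc3)cc1-c1c([C@H]4Oc5c(Br)c(OCc6ccccc6)c(Br)c(OCc6ccccc6)c5C[C@H]4O)cc(OCc3ccccc3)c(OCc3ccccc3)c1OCc1ccccc1)[C@H](OCc1ccccc1)C2 | intermediate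
19 | degalloyl theasinensin F (both flavan units 2R,3R) | Oc1cc(O)c2c(c1)O[C@H](c1cc(O)c(O)cc1-c1c([C@H]3Oc4cc(O)cc(O)c4C[C@H]3O)cc(O)c(O)c1O)[C@H](O)C2 | target

**Step count and risks**

Total steps: 13. Longest linear sequence: 9 steps (1 → 2 → 3 → 5 → 9 → 10 → 11 → 17 → 18 → 19; steps 1, 2, 3, 5, 6, 7, 11, 12, 13).

Steps most likely to fail:

1. Step 11 (proposed new method). After the first C–C bond the β-boryl benzylic cation may lose boron (net alkenyl transfer) or rotate before closure (2,3-trans product). The chiral acid may also fail to discriminate the alkene faces, or the benzylic cation may benzylate ring B instead. The fallback sets out from 11 and 15 and comes back at 18. KHF2 (MeOH/H2O) converts 11 into potassium (Z)-alkenyltrifluoroborate F1. BF3·OEt2 (CH2Cl2, −40 °C) then joins F1 to 15 by boron-to-carbon alkenyl transfer onto the o-quinone methide, a known metal-free coupling that keeps the olefin geometry, to give (Z)-2-(3-arylallyl)phenol F2. Ac2O/pyridine gives aryl acetate F3. Jacobsen epoxidation ((S,S)-(salen)MnCl, salen = N,N'-bis(3,5-di-tert-butylsalicylidene)-1,2-cyclohexanediamine, NaOCl, 4-phenylpyridine N-oxide, CH2Cl2, 0 °C), which is at its best with cis-disubstituted aryl alkenes, gives (2S,3R)-cis-epoxide F4. K2CO3/MeOH removes the acetate, and the phenol opens the epoxide at the benzylic carbon (6-endo, inversion at C2; CSA if closure is slow) to give 18.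

2. Step 5. Transmetalation of the ortho-hindered boronate may be slow, with competing protodeboronation, and oxidative addition into ring-A C–Br bonds would lead to oligomers. The fallback sets out from 5 and 7 and comes back at 9. LiCl-mediated insertion of zinc dust into the C–I bond of 5 (THF, 40 °C; the C–Br bonds are not attacked) gives arylzinc iodide F5. Negishi coupling of F5 with 7 (Pd(PtBu3)2, THF/NMP, rt → 40 °C) gives 9 without base and without a boron intermediate.

3. Step 7. The hindered aryl alkyne may not enter the vinylidene pathway, so that ordinary syn-hydroboration erodes the Z geometry on which the 2,3-cis relation depends. The fallback sets out from 9 and comes back at 11. Stork–Zhao olefination of 9 ((iodomethyl)triphenylphosphonium iodide, NaHMDS, THF/DMPU, −78 °C) gives (Z)-vinyl iodide F6. Stereoretentive Miyaura borylation of F6 (B2pin2, PdCl2(PPh3)2, KOPh, toluene, 50 °C) gives 11, the alkenyl C–I bond reacting well before the ring-A bromides.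

**Further compounds**

F1 | step 11 | potassium (Z)-alkenyltrifluoroborate (as 11 with BF3K in place of Bpin) | O(Cc1ccccc1)c1c(Br)c(OCc2ccccc2)c2c(c1Br)O[C@H](c1cc(OCc3ccccc3)c(OCc3ccccc3)cc1-c1c(/C=C\[B-](F)(F)F)cc(OCc3ccccc3)c(OCc3ccccc3)c1OCc1ccccc1)[C@H](OCc1ccccc1)C2.[K+]
F2 | step 11 | (Z)-2-(3-arylallyl)phenol (Z-CH=CH–CH2 link from the pyrogallol ring to C6 of 2,4-dibromo-3,5-bis(benzyloxy)phenol) | O(Cc1ccccc1)c1c(Br)c(OCc2ccccc2)c2c(c1Br)O[C@H](c1cc(OCc3ccccc3)c(OCc3ccccc3)cc1-c1c(/C=C\Cc4c(O)c(Br)c(OCc5ccccc5)c(Br)c4OCc5ccccc5)cc(OCc3ccccc3)c(OCc3ccccc3)c1OCc1ccccc1)[C@H](OCc1ccccc1)C2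
F3 | step 11 | aryl acetate of F2 | O(Cc1ccccc1)c1c(Br)c(OCc2ccccc2)c2c(c1Br)O[C@H](c1cc(OCc3ccccc3)c(OCc3ccccc3)cc1-c1c(/C=C\Cc4c(OC(C)=O)c(Br)c(OCc5ccccc5)c(Br)c4OCc5ccccc5)cc(OCc3ccccc3)c(OCc3ccccc3)c1OCc1ccccc1)[C@H](OCc1ccccc1)C2
F4 | step 11 | (2S,3R)-cis-epoxide of F3 (aryl-bearing carbon S) | O(Cc1ccccc1)c1c(Br)c(OCc2ccccc2)c2c(c1Br)O[C@H](c1cc(OCc3ccccc3)c(OCc3ccccc3)cc1-c1c([C@@H]4O[C@@H]4Cc5c(OC(C)=O)c(Br)c(OCc6ccccc6)c(Br)c5OCc6ccccc6)cc(OCc3ccccc3)c(OCc3ccccc3)c1OCc1ccccc1)[C@H](OCc1ccccc1)C2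
F5 | step 5 | arylzinc iodide (as 5 with ZnI in place of iodine) | O(Cc1ccccc1)c1c(Br)c(OCc2ccccc2)c2c(c1Br)O[C@H](c1cc(OCc3ccccc3)c(OCc3ccccc3)cc1[Zn]I)[C@H](OCc1ccccc1)C2
F6 | step 7 | (Z)-vinyl iodide (as 9 with (Z)-2-iodoethenyl in place of formyl) | O(Cc1ccccc1)c1c(Br)c(OCc2ccccc2)c2c(c1Br)O[C@H](c1cc(OCc3ccccc3)c(OCc3ccccc3)cc1-c1c(/C=C\I)cc(OCc3ccccc3)c(OCc3ccccc3)c1OCc1ccccc1)[C@H](OCc1ccccc1)C2
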